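## Structural features

The target 20 is a 3,4-dihydroisocoumarin (isochroman-1-one; C1 carbonyl, O2, C3, C4, C4a, C5–C8, C8a; side chain C1′–C11′). A benzene ring A (C4a, C5, C6, C7, C8, C8a) is fused along C4a–C8a to a six-membered lactone (C1, O2, C3, C4). Ring A is a resorcinol with free hydroxyls at C6 and C8, the C8 hydroxyl being hydrogen-bonded to the C1 carbonyl. Its two carbon substituents (C1 on C8a, C4 on C4a) are adjacent, so three contiguous positions (C4a, C8a, C8) and C6 must be filled with full regiocontrol. C3 (R) carries an unbranched chain whose C10′ (S) bears a methoxy group. Nine methylene groups separate the two stereocentres, so neither can direct the other and each must be set independently. The fragile parts are the lactone (base, nucleophiles), the electron-rich ring (oxidants, electrophiles) and the secondary methyl ether, which rules out aryl methyl ethers as phenol protection because boron-halide demethylation would endanger C10′–OMe. The real difficulty is the regiodefined tetrasubstitution of ring A together with an economical supply of two remote stereocentres. The key step uses the fact that C5–C8 with oxygen on C6 and C8 is a 1,3-dioxygenated diene, and that the C4a–C8a edge with C4 and C1 attached is the triple bond of an alk-2-ynoate whose C3 oxygen sits δ to the ester carbon.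

## Logic of the disconnections

20 ⇒ 18 (through 19). The acyl–oxygen bond O2–C1 is cut and the hydroxyls at C6, C8 and C3 are returned to silyl ethers. The cut is placed here because the C3 oxygen stands δ to C1, so closure is a six-membered transesterification that touches neither stereocentre. The gain is that the lactone and the free phenols are absent from all earlier intermediates. The demand is one mild acidic operation that removes silyl groups of two different stabilities and closes the ring while the C10′ methyl ether stays.

18 ⇒ 12 + 16 (through 17). The ring bonds C8–C8a and C5–C4a are cut and, formally, a two-carbon bridge is put back between C5 and C8. These bonds flank the fully substituted C4a–C8a edge, so cutting them turns that edge into an alkyne that already carries C1 and C4, and turns C5–C8 with both oxygens into a diene. The gain is large: ring A and its regiochemistry reduce to an open-chain compound 12, which holds both stereocentres, and the achiral 16. The demand is a regioselective cycloaddition and clean loss of ethene at a temperature that 12 tolerates.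

12 ⇒ 11. The O–Si bond at C5 is cut. The hydroxyl is masked so that it stays inert in the hot, silyl-donor-rich medium of the ring-forming step; the gain is only one of handling. The demand is silylation without a nucleophile that could add to the conjugated triple bond.

11 ⇒ 8 + 9 (through 10). The C3–C4 bond of 11 (C4a–C4 of 20) is cut. A carbinol β to a propargylic carbon is the retron of an acetylide opening an epoxide. The gain is that C1, C8a and C4a come from commercial 9 and the C3 stereocentre comes ready-made in 8. The demand is that an ester-bearing, thermally labile acetylide attack only the terminal epoxide carbon at low temperature.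

8 ⇒ 7 ⇒ 6. The two C–O bonds of the oxirane are cut back to a terminal alkene. The existing stereocentre is too far away to induce the new one, so the configuration must come from a catalyst. The gain is the removal of one stereocentre and of all oxygen functionality at that terminus. The demand is a resolution with a high selectivity factor, and the loss of the unwanted epimer is accepted.

6 ⇒ 4 ⇒ 1 + 2 (through 5 and 3). First the O–CH3 bond is cut, then C3–C4 of 4 (C9′–C8′ of 20). A carbinol with a carbon chain on the adjacent CH2 is the retron of an organometallic opening a chiral-pool epoxide. The gain is two commercial fragments, one of which supplies C10′ in enantiopure form. The demand is attack at the unsubstituted epoxide carbon only, and an ether formation that leaves the stereocentre alone.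

16 ⇒ 14 ⇒ 13 (through 15). The two O–Si bonds are cut in turn. 16 is the doubly enolised, doubly silylated form of the symmetric dione, so symmetry makes the first enolisation unambiguous. The demand is kinetic deprotonation at C6 of 14, O-silylation, and strict exclusion of moisture.

## Other disconnections considered

Alternative 1: The cut is C4a–C4 together with O2–C1, so ring A is bought intact and only the lactone is made.
- Forward step: 2,4-bis(benzyloxy)benzoic acid A1 would be joined to epoxide 8 under divalent palladium catalysis. The carboxylate directs palladation of the single free ortho C–H bond, the aryl–palladium bond opens 8 at its unsubstituted carbon, and the alkoxide closes onto the carboxyl to give (3R)-6,8-bis(benzyloxy)-3-[(10S)-10-methoxyundecyl]isochroman-1-one A2. Hydrogenolysis of the benzyl ethers would then give 20.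
- In its favour: the arene is not built at all, regiochemistry is trivial because A1 has only one ortho hydrogen, and the C3–O bond of 8 is never broken.
- Against it here: A1 is an electron-rich ortho-alkoxy acid of the kind that tends to lose CO2 under palladium and heat. The epoxide is unactivated, long-chain and carries a Lewis-basic ether. Reactions of this type are normally run with the epoxide in excess, and here the epoxide is the four-step chiral partner.
- Comparison: on step economy this plan is better than the chosen one (about six steps in the longest line against eight) and it is more convergent. On stereochemical integrity the two are equal, since both carry 8 through unchanged. On mechanism the chosen cycloaddition is preferred: it is neutral, has close analogy for exactly this substitution pattern, and uses the cheap achiral partner in excess.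

Alternative 2: The cuts are C1′–C2′ and C8′–C9′ in the side chain.
- Forward step: the di-Grignard reagent A3 would open two molecules of (R)-epichlorohydrin A4 at the epoxide CH2 under copper catalysis, giving (2R,12R)-1,13-dichlorotridecane-2,12-diol A5. Double ring closure would give the bis-epoxide A6; reductive opening of one oxirane and O-methylation would then arrive at 8.
- In its favour: both stereocentres come from one inexpensive chiral-pool reagent in a single operation, with no resolution. The same (R) terminus serves as the (R)-epoxide at one end and, once its CH2Cl has become CH3, as the (S)-carbinol at the other.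
- Against it here: it is a chain construction and says nothing about ring A or the lactone, so it can only replace steps 1–4. The two identical ends of A6 must be told apart statistically. A bifunctional Grignard reagent is harder to form cleanly than a monofunctional one.
- Comparison: on stereochemistry it is better than steps 1–4, and its key reaction is of the same type and reliability as step 1. On step count to 8 it is equal (four operations). On material balance the statistical differentiation costs about what the resolution in step 4 costs. It is therefore a possible substitute for the early steps, not a rival to the ring construction.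

Alternative 3: The cuts are C8a–C4a and C7–C6, with O2–C1 broken and re-formed.
- Forward step: methyl acetoacetate A7 would add in Michael fashion to (6R)-6-[(10S)-10-methoxyundecyl]-5,6-dihydro-2H-pyran-2-one A8, which could come from 11 by cis-selective semi-hydrogenation and lactonisation. A Claisen closure of the acetoacetate methyl onto the lactone carbonyl, and return of the freed C3 alkoxide onto the ester, would give the bicyclic enol-dione A9. A dehydrogenation would then be needed to reach 20.
- In its favour: no protecting groups at all, inexpensive enolate chemistry of a classical type, regiochemistry fixed by connectivity, and the C4a epimers of A9 are irrelevant because aromatisation removes that centre.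
- Against it here: A9 is two hydrogens short of aromatic, and oxidising it in the presence of the very electron-rich product invites over-oxidation or ring halogenation. Under the basic conditions A8 can open by elimination across C4–C3 (numbering of 20), which breaks the C3–O bond and puts the stereocentre at risk. The Claisen step must proceed through the less acidic methyl group.
- Comparison: on protecting-group economy this plan is better than the chosen one. On step count from 8 it is equal (four steps each). On redox economy and on safety of the C3 stereocentre the chosen plan is better, because it keeps C3–O intact under neutral conditions and delivers ring A at the correct oxidation level.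

Key step: step 9

Remark on the chemistry: the usual sense of the hydrolytic kinetic resolution of alkyl oxiranes is assumed, with the (R,R)-catalyst hydrating the (S)-configured epoxide; in step 4 "salen" stands for the dianion of (R,R)-N,N′-bis(3,5-di-tert-butylsalicylidene)cyclohexane-1,2-diamine and the complex is an acetate of trivalent cobalt.

Step 1
Reactants: 1 10-bromodec-1-ene; 2 (S)-propylene oxide
Product: 4 (2S)-tridec-12-en-2-ol, via dec-9-enylmagnesium bromide 3 (not isolated)
Conditions: Mg, THF, rt → 40 °C; CuI (10 mol%), then 2, THF, −30 → 0 °C; aq. NH4Cl
Reagents that add atoms: none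
Why: Grignard formation, then copper-catalysed SN2 opening of the terminal epoxide at its unsubstituted CH2; the C–O bond at the stereocentre of 2 is not broken, so its (S) configuration becomes C2 of 4 (the later C10′).

Step 2
Reactants: 4 (2S)-tridec-12-en-2-ol
Product: 6 (12S)-12-methoxytridec-1-ene, via sodium alkoxide 5 (not isolated)
Conditions: NaH, THF, 0 °C; MeI, 0 °C → rt
Reagents that add atoms: iodomethane, CI
Why: Williamson ether synthesis; the reaction takes place at oxygen, so the configuration is retained, and the terminal alkene is inert.

Step 3
Reactants: 6 (12S)-12-methoxytridec-1-ene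
Product: 7 2-[(10S)-10-methoxyundecyl]oxirane as a mixture of both C2 epimers
Conditions: mCPBA, NaHCO3, CH2Cl2, 0 °C → rt
Reagents that add atoms: 3-chloroperoxybenzoic acid (mCPBA), O=C(OO)c1cccc(Cl)c1
Why: Prilezhaev epoxidation of a monosubstituted alkene; the remote stereocentre exerts no facial control, so no selectivity is expected and the configuration is settled in step 4.

Step 4
Reactants: 7 2-[(10S)-10-methoxyundecyl]oxirane (both C2 epimers)
Product: 8 (2R)-2-[(10S)-10-methoxyundecyl]oxirane
Conditions: (R,R)-(salen)Co(OAc) (0.5–1 mol%), H2O (0.55 equiv), THF (min.), 0 °C → rt; separation from the diol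
Reagents that add atoms: none
Why: Jacobsen hydrolytic kinetic resolution; the chiral cobalt Lewis acid delivers water to the terminal carbon of the (2S) epimer much faster and leaves the (2R) epoxide. Because the other stereocentre is remote, the epimer pair behaves like a racemate and the catalyst alone sets C2 (the later C3).

Step 5
Reactants: 8 (2R)-2-[(10S)-10-methoxyundecyl]oxirane; 9 methyl propiolate
Product: 11 methyl (5R,15S)-5-hydroxy-15-methoxyhexadec-2-ynoate, via methyl 3-lithiopropiolate 10 (not isolated)
Conditions: 9 (3 equiv), n-BuLi, THF, −78 °C; BF3·OEt2, then 8, −78 °C; aq. NH4Cl at −78 °C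
Reagents that add atoms: none
Why: Yamaguchi–Hirao alkynylation; the ester-stabilised lithium acetylide opens the BF3-activated epoxide by SN2 attack at the terminal CH2 at −78 °C, below the temperature at which the acetylide decomposes. The stereocentre is not involved and becomes C5 (R).

Step 6
Reactants: 11 methyl (5R,15S)-5-hydroxy-15-methoxyhexadec-2-ynoate
Product: 12 methyl (5R,15S)-5-(tert-butyldimethylsilyloxy)-15-methoxyhexadec-2-ynoate
Conditions: TBSOTf, 2,6-lutidine, CH2Cl2, −78 → 0 °C
Reagents that add atoms: tert-butyldimethylsilyl triflate, CC(C)(C)[Si](C)(C)OS(=O)(=O)C(F)(F)F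
Why: Silyl triflate silylation of a secondary alcohol with a hindered, non-nucleophilic base, so that no amine can add to the conjugated alkyne; the TBS ether survives chromatography and the heat of step 9.

Step 7
Reactants: 13 cyclohexane-1,3-dione
Product: 14 3-(trimethylsilyloxy)cyclohex-2-en-1-one
Conditions: TMSCl, Et3N, THF, 0 °C → rt; filtration under Ar, distillation
Reagents that add atoms: chlorotrimethylsilane, C[Si](C)(C)Cl
Why: O-silylation of the enol of a cyclic 1,3-dione; the product is moisture-sensitive, so it is isolated without aqueous work-up.

Step 8
Reactants: 14 3-(trimethylsilyloxy)cyclohex-2-en-1-one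
Product: 16 1,3-bis(trimethylsilyloxy)cyclohexa-1,3-diene, via lithium dienolate 15 (not isolated)
Conditions: LDA, THF, −78 °C; TMSCl, −78 °C → rt; pentane, filtration, distillation
Reagents that add atoms: chlorotrimethylsilane, C[Si](C)(C)Cl
Why: Kinetic deprotonation at C6 (the α′ position) by LDA and O-silylation of the cross-conjugated enolate give the 1,3-dioxygenated diene.

Step 9
Reactants: 12 methyl (5R,15S)-5-(tert-butyldimethylsilyloxy)-15-methoxyhexadec-2-ynoate; 16 1,3-bis(trimethylsilyloxy)cyclohexa-1,3-diene
Product: 18 methyl 2-[(2R,12S)-2-(tert-butyldimethylsilyloxy)-12-methoxytridecyl]-4,6-bis(trimethylsilyloxy)benzoate, via bicyclo[2.2.2]octadiene adduct 17 (not isolated)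
Conditions: 16 (3 equiv), neat, Ar, sealed pressure tube, 170 °C; volatiles and excess 16 removed in vacuo, crude 18 carried on
Reagents that add atoms: none
Why: A thermal, concerted but asynchronous (4+2) cycloaddition of the electron-rich diene 16 to the electron-poor triple bond of 12 gives the bicyclo[2.2.2]octa-2,5-diene 17, which at the same temperature undergoes a retro-(4+2) reaction that expels its saturated two-carbon bridge as ethene and leaves ring A aromatic. The closest known reaction type is the Alder–Rickert benzannulation of 1,3-bis(silyloxy)cyclohexa-1,3-dienes with acetylenic esters to 6-substituted 2,4-dioxygenated benzoates. Ring A is closed intermolecularly by cycloaddition, with C5–C8 coming from the diene and C4a and C8a from the alkyne, and with C5–C4a and C8–C8a formed in the same step; no tether is cyclised. No lasting stereocentre is created: the two bridgehead centres of 17 vanish on aromatisation, and C5 and C15 of 12 are spectators that cannot epimerise in a neutral medium. The selectivity needed is regiochemical, and polarity matching secures it: both silyloxy groups push electron density to the unsubstituted diene terminus, which bonds to the electrophilic β-carbon of the ynoate, so the oxygen-bearing terminus ends next to the ester carbon. Loss of gaseous ethene and the gain of aromaticity make the sequence irreversible, and the excess of 16 allows for its slow thermal isomerisation. The TBS ether keeps the C5 oxygen out of silyl exchange with 16, and the methyl ester, the methyl ether and the silyl ethers are inert under these neutral conditions.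

Step 10
Reactants: 18 methyl 2-[(2R,12S)-2-(tert-butyldimethylsilyloxy)-12-methoxytridecyl]-4,6-bis(trimethylsilyloxy)benzoate
Product: 20 (3R)-6,8-dihydroxy-3-[(10S)-10-methoxyundecyl]isochroman-1-one (target), via triol methyl ester 19 (not isolated)
Conditions: p-TsOH·H2O (0.3 equiv), MeOH, rt → 40 °C; then evaporation, toluene, 80 °C
Reagents that add atoms: none
Why: Acid-catalysed methanolysis cleaves the aryl TMS ethers quickly and the secondary TBS ether more slowly; after the solvent switch the C3 hydroxyl attacks the protonated ester (intramolecular transesterification, 6-exo-trig) and methanol is driven off. The C3–O and C10′–O bonds are never broken, so both configurations are retained, and the aliphatic methyl ether is stable to sulfonic acid.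

Compound list

1 | 10-bromodec-1-ene | C=CCCCCCCCCBr | starting material
2 | (S)-propylene oxide, (2S)-2-methyloxirane | C[C@H]1CO1 | starting material
3 | dec-9-enylmagnesium bromide (not isolated) | C=CCCCCCCCC[Mg]Br | intermediate
4 | (2S)-tridec-12-en-2-ol | C[C@H](O)CCCCCCCCCC=C | intermediate
5 | sodium (2S)-tridec-12-en-2-olate (not isolated) | C[C@H]([O-])CCCCCCCCCC=C.[Na+] | intermediate
6 | (12S)-12-methoxytridec-1-ene | CO[C@@H](C)CCCCCCCCCC=C | intermediate
7 | 2-[(10S)-10-methoxyundecyl]oxirane, both C2 epimers | CO[C@@H](C)CCCCCCCCCC1CO1 | intermediate
8 | (2R)-2-[(10S)-10-methoxyundecyl]oxirane | CO[C@@H](C)CCCCCCCCC[C@@H]1CO1 | intermediate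
9 | methyl propiolate | C#CC(=O)OC | starting material
10 | methyl 3-lithioprop-2-ynoate (not isolated) | [Li]C#CC(=O)OC | intermediate
11 | methyl (5R,15S)-5-hydroxy-15-methoxyhexadec-2-ynoate | CO[C@@H](C)CCCCCCCCC[C@@H](O)CC#CC(=O)OC | intermediate
12 | methyl (5R,15S)-5-(tert-butyldimethylsilyloxy)-15-methoxyhexadec-2-ynoate | CO[C@@H](C)CCCCCCCCC[C@H](CC#CC(=O)OC)O[Si](C)(C)C(C)(C)C | intermediate
13 | cyclohexane-1,3-dione | O=C1CCCC(=O)C1 | starting material
14 | 3-(trimethylsilyloxy)cyclohex-2-en-1-one | C[Si](C)(C)OC1=CC(=O)CCC1 | intermediate
15 | lithium 5-(trimethylsilyloxy)cyclohexa-1,5-dien-1-olate (not isolated) | [Li+].[O-]C1=CCCC(O[Si](C)(C)C)=C1 | intermediate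
16 | 1,3-bis(trimethylsilyloxy)cyclohexa-1,3-diene | C[Si](C)(C)OC1=CC(O[Si](C)(C)C)=CCC1 | intermediate
17 | methyl 3-[(2R,12S)-2-(tert-butyldimethylsilyloxy)-12-methoxytridecyl]-1,5-bis(trimethylsilyloxy)bicyclo[2.2.2]octa-2,5-diene-2-carboxylate, bridgehead epimers (not isolated) | CO[C@@H](C)CCCCCCCCC[C@H](CC1=C(C(=O)OC)C2(O[Si](C)(C)C)CCC1C(O[Si](C)(C)C)=C2)O[Si](C)(C)C(C)(C)C | intermediate
18 | methyl 2-[(2R,12S)-2-(tert-butyldimethylsilyloxy)-12-methoxytridecyl]-4,6-bis(trimethylsilyloxy)benzoate | CO[C@@H](C)CCCCCCCCC[C@H](Cc1cc(O[Si](C)(C)C)cc(O[Si](C)(C)C)c1C(=O)OC)O[Si](C)(C)C(C)(C)C | intermediate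
19 | methyl 2,4-dihydroxy-6-[(2R,12S)-2-hydroxy-12-methoxytridecyl]benzoate (not isolated) | CO[C@@H](C)CCCCCCCCC[C@@H](O)Cc1cc(O)cc(O)c1C(=O)OC | intermediate
20 | (3R)-6,8-dihydroxy-3-[(10S)-10-methoxyundecyl]isochroman-1-one | CO[C@@H](C)CCCCCCCCC[C@@H]1Cc2cc(O)cc(O)c2C(=O)O1 | target

Total step count: 10. Longest linear sequence: 8 steps (1–6, 9, 10); the diene arm (steps 7 and 8) is two steps and joins at step 9.

Steps least certain to work

Step 9 (key step). The most likely failure is that the diene is consumed by thermal 1,5-hydrogen shift, silyl transfer or oligomerisation faster than it adds to the β-alkyl-substituted ynoate, so that conversion stalls. Too low a temperature could also leave the bicyclic adduct without ethene loss. The fallback gives up the ring construction and attaches a ready-made arene; it sets out from 8 and returns at 20.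
- 5-Bromoresorcinol would be benzylated (BnBr, K2CO3, DMF) to 1,3-bis(benzyloxy)-5-bromobenzene F1.
- Magnesium in THF converts it into [3,5-bis(benzyloxy)phenyl]magnesium bromide F2, which under CuI catalysis opens 8 at its CH2 to give (2R,12S)-1-[3,5-bis(benzyloxy)phenyl]-12-methoxytridecan-2-ol F3.
- NBS in MeCN at 0 °C brominates the ring position between the side chain and one benzyloxy group, para to the other, giving (2R,12S)-1-[3,5-bis(benzyloxy)-2-bromophenyl]-12-methoxytridecan-2-ol F4.
- Carbonylative lactonisation (Pd(OAc)2, Xantphos, CO, Et3N, toluene, 100 °C) closes (3R)-6,8-bis(benzyloxy)-3-[(10S)-10-methoxyundecyl]isochroman-1-one F5, the same compound as A2.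
- Hydrogenolysis (H2, Pd/C, EtOAc) gives 20.

Step 5. The lithiated propiolate may decompose or condense with itself before it attacks, or BF3 may rearrange or open the epoxide, all of which waste the chiral partner. The fallback installs the three-carbon unit in two stages; it sets out from 8 and returns at 12.
- Lithium acetylide–ethylenediamine complex in DMSO opens 8 to (4R,14S)-14-methoxypentadec-1-yn-4-ol F6.
- TBSCl and imidazole in DMF give (4R,14S)-4-(tert-butyldimethylsilyloxy)-14-methoxypentadec-1-yne F7.
- n-BuLi in THF at −78 °C forms [(4R,14S)-4-(tert-butyldimethylsilyloxy)-14-methoxypentadec-1-yn-1-yl]lithium F8, which is acylated with methyl chloroformate to give 12.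

Step 4. Hydrolysis of the unwanted epimer may be slow or incomplete because the lipophilic substrate mixes poorly with water, which would leave epimeric contamination at the later C3; half of the material is lost in any case. The fallback takes both stereocentres from the chiral pool; it sets out from 2 and returns at 8, replacing steps 1–4.
- 1-Bromo-7-chloroheptane and magnesium give (7-chloroheptyl)magnesium bromide F9 by insertion into the C–Br bond; under CuI catalysis it opens 2 to (2S)-10-chlorodecan-2-ol F10.
- Methylation (NaH, MeI) gives (9S)-1-chloro-9-methoxydecane F11.
- Magnesium in refluxing THF gives [(9S)-9-methoxydecyl]magnesium chloride F12, which opens (R)-epichlorohydrin A4 at the epoxide CH2 (CuI cat., −40 °C) to (2R,12S)-1-chloro-12-methoxytridecan-2-ol F13.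
- NaOH closes F13 to 8.

Step 10. The sequence may stall at the open hydroxy ester, because acyl substitution at a hindered, hydrogen-bonded, electron-rich ester is slow, or the TBS ether may cleave sluggishly. The fallback replaces attack at the ester carbonyl by SN2 cleavage at the ester methyl group and lactonisation of the free acid; it sets out from 18 and returns at 20.
- HF·pyridine in THF removes all three silyl groups, and 19 is isolated.
- LiI in refluxing EtOAc followed by dilute HCl gives 2,4-dihydroxy-6-[(2R,12S)-2-hydroxy-12-methoxytridecyl]benzoic acid F14.
- As a δ-hydroxy acid, F14 should close to 20 on standing with a trace of acid at room temperature, or with EDC·HCl in CH2Cl2.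

Further compounds

F1 | step 9 | 1,3-bis(benzyloxy)-5-bromobenzene | Brc1cc(OCc2ccccc2)cc(OCc2ccccc2)c1
F2 | step 9 | [3,5-bis(benzyloxy)phenyl]magnesium bromide | Br[Mg]c1cc(OCc2ccccc2)cc(OCc2ccccc2)c1
F3 | step 9 | (2R,12S)-1-[3,5-bis(benzyloxy)phenyl]-12-methoxytridecan-2-ol | CO[C@@H](C)CCCCCCCCC[C@@H](O)Cc1cc(OCc2ccccc2)cc(OCc2ccccc2)c1
F4 | step 9 | (2R,12S)-1-[3,5-bis(benzyloxy)-2-bromophenyl]-12-methoxytridecan-2-ol | CO[C@@H](C)CCCCCCCCC[C@@H](O)Cc1cc(OCc2ccccc2)cc(OCc2ccccc2)c1Br
F5 | step 9 | (3R)-6,8-bis(benzyloxy)-3-[(10S)-10-methoxyundecyl]isochroman-1-one | CO[C@@H](C)CCCCCCCCC[C@@H]1Cc2cc(OCc3ccccc3)cc(OCc3ccccc3)c2C(=O)O1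
F6 | step 5 | (4R,14S)-14-methoxypentadec-1-yn-4-ol | CO[C@@H](C)CCCCCCCCC[C@@H](O)CC#C
F7 | step 5 | (4R,14S)-4-(tert-butyldimethylsilyloxy)-14-methoxypentadec-1-yne | CO[C@@H](C)CCCCCCCCC[C@H](CC#C)O[Si](C)(C)C(C)(C)C
F8 | step 5 | [(4R,14S)-4-(tert-butyldimethylsilyloxy)-14-methoxypentadec-1-yn-1-yl]lithium | CO[C@@H](C)CCCCCCCCC[C@H](CC#C[Li])O[Si](C)(C)C(C)(C)C
F9 | step 4 | (7-chloroheptyl)magnesium bromide | ClCCCCCCC[Mg]Br
F10 | step 4 | (2S)-10-chlorodecan-2-ol | C[C@H](O)CCCCCCCCCl
F11 | step 4 | (9S)-1-chloro-9-methoxydecane | CO[C@@H](C)CCCCCCCCCl
F12 | step 4 | [(9S)-9-methoxydecyl]magnesium chloride | CO[C@@H](C)CCCCCCCC[Mg]Cl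
F13 | step 4 | (2R,12S)-1-chloro-12-methoxytridecan-2-ol | CO[C@@H](C)CCCCCCCCC[C@@H](O)CCl
F14 | step 10 | 2,4-dihydroxy-6-[(2R,12S)-2-hydroxy-12-methoxytridecyl]benzoic acid | CO[C@@H](C)CCCCCCCCC[C@@H](O)Cc1cc(O)cc(O)c1C(=O)O
A1 | alternative 1 | 2,4-bis(benzyloxy)benzoic acid | O=C(O)c1ccc(OCc2ccccc2)cc1OCc1ccccc1
A2 | alternative 1 | (3R)-6,8-bis(benzyloxy)-3-[(10S)-10-methoxyundecyl]isochroman-1-one | CO[C@@H](C)CCCCCCCCC[C@@H]1Cc2cc(OCc3ccccc3)cc(OCc3ccccc3)c2C(=O)O1
A3 | alternative 2 | heptane-1,7-diylbis(magnesium bromide) | Br[Mg]CCCCCCC[Mg]Br
A4 | alternative 2 | (R)-epichlorohydrin, (2R)-2-(chloromethyl)oxirane | ClC[C@H]1CO1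
A5 | alternative 2 | (2R,12R)-1,13-dichlorotridecane-2,12-diol | ClC[C@H](O)CCCCCCCCC[C@@H](O)CCl
A6 | alternative 2 | (2R,2′R)-2,2′-(nonane-1,9-diyl)bis(oxirane) | C1O[C@@H]1CCCCCCCCC[C@@H]1CO1
A7 | alternative 3 | methyl acetoacetate (methyl 3-oxobutanoate) | COC(=O)CC(C)=O
A8 | alternative 3 | (6R)-6-[(10S)-10-methoxyundecyl]-5,6-dihydro-2H-pyran-2-one | CO[C@@H](C)CCCCCCCCC[C@@H]1CC=CC(=O)O1
A9 | alternative 3 | (3R)-8-hydroxy-3-[(10S)-10-methoxyundecyl]-3,4,4a,5-tetrahydro-1H-isochromene-1,6(7H)-dione (enol form, both C4a epimers) | CO[C@@H](C)CCCCCCCCC[C@@H]1CC2CC(=O)CC(O)=C2C(=O)O1
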